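Retrosynthetic overview
1. Numbering (lindenane type): cyclopropane C1–C2–C3; five-membered ring C1, C3, C4, C5, C10; six-membered ring C = C5–C10 (C8=O, C9–OH, CH3-14 on C10); C15 = CH2 on C4; C11 = the quaternary ester carbon on C15, which the target bonds to C7 of the other unit; the tricycle C1–C10 + C14 is named 11,12,13,15-tetranorlindenane.
2. The target is a C2-symmetric head-to-tail cyclodimer with the 12-membered ring C7–C11'–C15'–C4'=C5'–C6'=C7'–C11–C15–C4=C5–C6=(C7). Both C7–C11 bonds (α-carbon of a linearly conjugated 2,4-dienone to α-carbon of a methyl ester) are cut, the second being the ring-closing bond, which leaves one monomer with C7–I and a tertiary C11–Br.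
3. Enabling feature: ring C and the five-membered ring lock the diene C4=C5–C6=C7 s-trans, so the C15–C11 arm and C7 of one unit cannot meet; two units must pair head to tail, and the C2 axis makes both bond formations the same reaction.
4. Monomer and ring order: cyclopropane and five-membered ring together from (S)-epichlorohydrin by epoxide-carbenoid cyclopropanation (sets C1, C3; step 2), ring C by a facially controlled Diels–Alder reaction (sets C10; step 6), side chain by Negishi coupling at C4, 12-membered ring (step 12), C9–OH last under thermodynamic control.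

Key step: step 12

Assumption: the (S,S) antipode of the bi(oxazoline) ligand is taken as the one that delivers the (11R) centres; if the sense of induction proves opposite, the mirror-image ligand is used with no other change.

Step 1
Reactants: 1 (S)-epichlorohydrin; 2 but-2-en-1-ylmagnesium chloride
Product: 4 (2S)-2-(2-methylbut-3-en-1-yl)oxirane, via chlorohydrin 3 (not isolated)
Conditions: THF, −30 → 0 °C, no copper salt; then aq NaOH, rt
Reagents that add atoms: none
Why: Grignard opening of an epoxide, in which the allylic reagent reacts through its γ-carbon (SE2') at the epoxide CH2, followed by base closure of the chlorohydrin to the new epoxide without touching the C2 stereocentre; the methyl-bearing carbon forms as an epimer mixture that is erased in step 4.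

Step 2
Reactants: 4 (2S)-2-(2-methylbut-3-en-1-yl)oxirane
Product: 5 (1S,2S,5S)-4-methylbicyclo[3.1.0]hexan-2-ol (C4 epimers)
Conditions: 2,2,6,6-tetramethylpiperidine, n-BuLi, t-BuOMe, 0 °C → rt
Reagents that add atoms: none
Why: intramolecular cyclopropanation by a lithium amide-generated α-lithiated terminal epoxide, which acts as a carbenoid toward the pendant alkene; C1 and C5 of the bicycle are set by the epoxide stereocentre (hydroxyl trans to the cyclopropane CH2).

Step 3
Reactants: 5 (1S,2S,5S)-4-methylbicyclo[3.1.0]hexan-2-ol
Product: 6 (1S,5S)-4-methylbicyclo[3.1.0]hexan-2-one (C4 epimers)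
Conditions: TEMPO (cat.), KBr (cat.), NaOCl, NaHCO3, CH2Cl2/H2O, 0 °C
Reagents that add atoms: none
Why: TEMPO/hypochlorite oxidation of a secondary alcohol, which leaves the cyclopropane untouched.

Step 4
Reactants: 6 (1S,5S)-4-methylbicyclo[3.1.0]hexan-2-one
Product: 7 (1S,5R)-4-methylbicyclo[3.1.0]hex-3-en-2-one
Conditions: IBX, DMSO, 70 °C
Reagents that add atoms: none
Why: IBX dehydrogenation of a ketone; only C3 can enolise (C1 is a cyclopropane carbon), so the C3=C4 enone forms and the C4 epimers converge.

Step 5
Reactants: 8 methyl vinyl ketone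
Product: 9 2-(triisopropylsilyloxy)buta-1,3-diene
Conditions: i-Pr3SiOTf, Et3N, Et2O, 0 °C → rt
Reagents that add atoms: triisopropylsilyl trifluoromethanesulfonate, CC(C)[Si](C(C)C)(C(C)C)OS(=O)(=O)C(F)(F)F
Why: O-silylation of the methyl-side enol of an enone with a silyl triflate and amine base, the standard entry to 2-silyloxybutadienes.

Step 6
Reactants: 7 (1S,5R)-4-methylbicyclo[3.1.0]hex-3-en-2-one; 9 2-(triisopropylsilyloxy)buta-1,3-diene
Product: 10 (1R,3S,5S,10S)-8-(triisopropylsilyloxy)-11,12,13,15-tetranorlinden-7-en-4-one
Conditions: AlBr3/AlMe3 (10:1, 20 mol%), 9 (2 equiv), toluene/CH2Cl2, −5 °C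
Reagents that add atoms: none
Why: mixed-Lewis-acid Diels–Alder reaction of a hindered β-methyl cycloalkenone with a 2-silyloxydiene, in which the CH2 terminus next to the silyloxy carbon bonds to the β-carbon C10 and the diene adds anti to the cyclopropane CH2; this sets C10 (CH3-14 syn to the cyclopropane CH2), gives a cis ring fusion (C5 is later made planar) and leaves a regiodefined C7=C8 silyl enol ether.

Step 7
Reactants: 10 the Diels–Alder adduct
Product: 11 (1R,3S,10S)-8-(triisopropylsilyloxy)-11,12,13,15-tetranorlindena-4,7-dien-4-yl trifluoromethanesulfonate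
Conditions: KN(SiMe3)2, PhNTf2, THF, −78 → 0 °C
Reagents that add atoms: N-phenylbis(trifluoromethanesulfonimide), O=S(=O)(N(c1ccccc1)S(=O)(=O)C(F)(F)F)C(F)(F)F
Why: enol triflate formation, in which the C4 ketone can enolise only toward C5 (C3 is a cyclopropane carbon) and O-sulfonylation of that enolate gives the C4=C5 enol triflate while the silyl enol ether is inert.

Step 8
Reactants: 11 the enol triflate; 12 methyl 3-bromo-2-methylpropanoate (racemic)
Product: 14 methyl 2-methyl-3-[(1R,3S,10S)-8-(triisopropylsilyloxy)-11,12,13,15-tetranorlindena-4,7-dien-4-yl]propanoate, via organozinc 13 (not isolated)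
Conditions: 12, Zn dust, I2 (cat.), DMA, 70 °C; then 11, PdCl2(dppf) (5 mol%), THF/DMA, 50 °C
Reagents that add atoms: none
Why: Negishi coupling, in which zerovalent palladium inserts into the enol triflate, the primary alkylzinc transmetalates and the dppf ligand favours reductive elimination over β-hydride loss; the side-chain stereocentre is not controlled and becomes planar in step 12.

Step 9
Reactants: 14 the ester
Product: 15 methyl 2-bromo-2-methyl-3-[(1R,3S,10S)-8-(triisopropylsilyloxy)-11,12,13,15-tetranorlindena-4,7-dien-4-yl]propanoate (epimers at the bromine-bearing carbon)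
Conditions: LiN(i-Pr)2, THF, −78 °C; then BrCCl2CCl2Br
Reagents that add atoms: 1,2-dibromo-1,1,2,2-tetrachloroethane, BrC(Cl)(Cl)C(Cl)(Cl)Br
Why: α-bromination of an ester enolate by a positive-bromine donor; with the C8 ketone masked as its silyl enol ether the ester α-proton is the only acidic site, and C-bromination gives the tertiary α-bromo ester.

Step 10
Reactants: 15 the bromo ester
Product: 16 methyl 2-bromo-2-methyl-3-[(1R,3S,10S)-8-oxo-11,12,13,15-tetranorlindena-4,6-dien-4-yl]propanoate (epimers at the bromine-bearing carbon)
Conditions: DDQ, 2,6-lutidine, CH2Cl2, 0 °C → rt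
Reagents that add atoms: none
Why: DDQ dehydrogenation of a silyl enol ether, in which the doubly allylic hydride at C6 is removed to give a silyloxy-stabilised pentadienyl cation and loss of the silyl group unveils the linearly conjugated C4=C5–C6=C7–C8=O dienone.

Step 11
Reactants: 16 the dienone
Product: 17 methyl 2-bromo-3-[(1R,3S,10S)-7-iodo-8-oxo-11,12,13,15-tetranorlindena-4,6-dien-4-yl]-2-methylpropanoate (epimers at the bromine-bearing carbon)
Conditions: I2, pyridine, CH2Cl2, 0 °C → rt
Reagents that add atoms: iodine, [I][I]
Why: α-iodination of an enone by the pyridine addition–iodination–elimination sequence, which functionalises only the α-carbon C7; pyridine is too weak a base to eliminate HBr from the tertiary bromide.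

Step 12
Reactants: 17 the iodo bromo monomer (two molecules)
Product: 19 9,9'-dideoxycycloshizukaol A, via open-chain dimer 18 (not isolated)
Conditions: NiBr2·MeOCH2CH2OMe (30 mol%), (4S,4'S)-4,4'-di(heptan-4-yl)-2,2'-bi(2-oxazoline) (36 mol%), Mn powder (4 equiv), DMA, slow addition of 17 to 0.01 M, 10 °C
Reagents that add atoms: none
Why: Proposed new method: a nickel-catalysed reductive cross-electrophile cyclodimerisation in which zerovalent nickel inserts into the C7–I bond of the α-iodo dienone, a monovalent nickel halide abstracts bromine from the tertiary α-bromo ester of a second molecule, the planar C11 radical is captured by the alkenylnickel species and C7–C11 forms by reductive elimination from trivalent nickel while Mn regenerates zerovalent nickel; the closest known reaction types are the nickel-catalysed reductive coupling of tertiary alkyl halides with aryl or alkenyl halides, the asymmetric reductive alkenylation of α-halo carbonyl compounds and the enantioconvergent nickel-catalysed coupling of racemic tertiary α-halo carbonyl electrophiles. The first C7–C11 bond joins two molecules head to tail (18) and the second closes the 12-membered ring, the mode of closure being an end-to-end macrocyclisation by C(sp2)–C(sp3) reductive elimination from a 13-membered nickelacycle. Both C11 centres arise from a planar radical, so the epimeric bromides converge and the configuration is set in the reductive elimination by the chiral bi(oxazoline)–nickel complex (catalyst control, CH3 against the CH2–tricycle arm), with the rigid seco-dimer expected to reinforce the like (11R,11'R) sense in the ring closure. Cross-coupling over homo-coupling is secured by the different activation modes of the C(sp2)–I and tertiary C(sp3)–Br bonds. Cyclodimerisation over self-closure is secured by the tricycle, which holds C4=C5–C6=C7 s-trans so that the C11 radical cannot reach C7 of its own unit, and high dilution favours closure of 18 over chain growth.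

Step 13
Reactants: 19 9,9'-dideoxycycloshizukaol A
Product: 20 9,9'-di-epi-cycloshizukaol A 9,9'-di-O-acetate
Conditions: Mn(OAc)3 (6 equiv), benzene, 80 °C
Reagents that add atoms: manganese triacetate, CC(=O)O[Mn](OC(C)=O)OC(C)=O
Why: α'-acetoxylation of an α,β-unsaturated ketone through its trivalent manganese enolate; C9 is the only α'-position and the acetate should enter anti to the axial CH3-14 (9α), a configuration that step 14 corrects.

Step 14
Reactants: 20 the diacetate
Product: 21 cycloshizukaol A
Conditions: K2CO3, MeOH, argon, 0 °C → rt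
Reagents that add atoms: none
Why: methanolysis of both acetates followed by base equilibration of each α-ketol through its enediolate to the equatorial 9β-alcohol (cis to CH3-14, hydrogen-bonded to C8=O, protonation anti to the axial methyl), which sets C9 as R; the conjugated C8 ketone is favoured over the transposed C9 ketone.

Compound list

1 | (S)-epichlorohydrin, (2S)-2-(chloromethyl)oxirane | ClC[C@@H]1CO1 | starting material
2 | but-2-en-1-ylmagnesium chloride | CC=CC[Mg]Cl | starting material
3 | (2S)-1-chloro-4-methylhex-5-en-2-ol (as chloromagnesium alkoxide, C4 epimers) | ClC[C@@H](O)CC(C)C=C | intermediate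
4 | (2S)-2-(2-methylbut-3-en-1-yl)oxirane (epimers at the methyl-bearing carbon) | C=CC(C)C[C@H]1CO1 | intermediate
5 | (1S,2S,5S)-4-methylbicyclo[3.1.0]hexan-2-ol (C4 epimers, OH trans to the cyclopropane CH2) | O[C@H]1CC(C)[C@@H]2C[C@H]12 | intermediate
6 | (1S,5S)-4-methylbicyclo[3.1.0]hexan-2-one (C4 epimers) | O=C1CC(C)[C@@H]2C[C@H]12 | intermediate
7 | (1S,5R)-4-methylbicyclo[3.1.0]hex-3-en-2-one | O=C1C=C(C)[C@@H]2C[C@H]12 | intermediate
8 | methyl vinyl ketone (but-3-en-2-one) | CC(=O)C=C | starting material
9 | 2-(triisopropylsilyloxy)buta-1,3-diene | C=CC(=C)O[Si](C(C)C)(C(C)C)C(C)C | intermediate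
10 | (1R,3S,5S,10S)-8-(triisopropylsilyloxy)-11,12,13,15-tetranorlinden-7-en-4-one (cis-fused; H-5, CH3-14 and the cyclopropane CH2 on one face) | O=C1[C@H]2CC=C(O[Si](C(C)C)(C(C)C)C(C)C)C[C@@]2(C)[C@@H]3C[C@H]13 | intermediate
11 | (1R,3S,10S)-8-(triisopropylsilyloxy)-11,12,13,15-tetranorlindena-4,7-dien-4-yl trifluoromethanesulfonate | FC(F)(F)S(=O)(=O)OC1=C2CC=C(O[Si](C(C)C)(C(C)C)C(C)C)C[C@@]2(C)[C@@H]3C[C@H]13 | intermediate
12 | methyl 3-bromo-2-methylpropanoate (racemic) | COC(=O)C(C)CBr | starting material
13 | (3-methoxy-2-methyl-3-oxopropyl)zinc bromide | COC(=O)C(C)C[Zn]Br | intermediate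
14 | methyl 2-methyl-3-[(1R,3S,10S)-8-(triisopropylsilyloxy)-11,12,13,15-tetranorlindena-4,7-dien-4-yl]propanoate (epimers at the side-chain carbon) | COC(=O)C(C)CC1=C2CC=C(O[Si](C(C)C)(C(C)C)C(C)C)C[C@@]2(C)[C@@H]3C[C@H]13 | intermediate
15 | methyl 2-bromo-2-methyl-3-[(1R,3S,10S)-8-(triisopropylsilyloxy)-11,12,13,15-tetranorlindena-4,7-dien-4-yl]propanoate (epimers at the bromine-bearing carbon) | COC(=O)C(C)(Br)CC1=C2CC=C(O[Si](C(C)C)(C(C)C)C(C)C)C[C@@]2(C)[C@@H]3C[C@H]13 | intermediate
16 | methyl 2-bromo-2-methyl-3-[(1R,3S,10S)-8-oxo-11,12,13,15-tetranorlindena-4,6-dien-4-yl]propanoate (epimers at the bromine-bearing carbon) | COC(=O)C(C)(Br)CC1=C2C=CC(=O)C[C@@]2(C)[C@@H]3C[C@H]13 | intermediate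
17 | methyl 2-bromo-3-[(1R,3S,10S)-7-iodo-8-oxo-11,12,13,15-tetranorlindena-4,6-dien-4-yl]-2-methylpropanoate (epimers at the bromine-bearing carbon) | COC(=O)C(C)(Br)CC1=C2C=C(I)C(=O)C[C@@]2(C)[C@@H]3C[C@H]13 | intermediate
18 | open-chain head-to-tail dimer: C7 of the unit that keeps its C–Br is bonded to the new (11R) quaternary carbon of the unit that keeps its C7–I | COC(=O)C(C)(Br)CC1=C2C=C(C(=O)C[C@@]2(C)[C@@H]3C[C@H]13)[C@](C)(C(=O)OC)CC1=C2C=C(I)C(=O)C[C@@]2(C)[C@@H]3C[C@H]13 | intermediate
19 | 9,9'-dideoxycycloshizukaol A, (1R,3S,10S,11R) in each half | COC(=O)[C@]1(C)CC2=C3C=C(C(=O)C[C@@]3(C)[C@@H]3C[C@H]23)[C@](C)(C(=O)OC)CC2=C3C=C1C(=O)C[C@@]3(C)[C@@H]1C[C@H]21 | intermediate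
20 | 9,9'-di-epi-cycloshizukaol A 9,9'-di-O-acetate, (9S,9'S), acetoxy groups trans to CH3-14 | COC(=O)[C@]1(C)CC2=C3C=C(C(=O)[C@@H](OC(C)=O)[C@@]3(C)[C@@H]3C[C@H]23)[C@](C)(C(=O)OC)CC2=C3C=C1C(=O)[C@@H](OC(C)=O)[C@@]3(C)[C@@H]1C[C@H]21 | intermediate
21 | cycloshizukaol A, (1R,3S,9R,10S,11R) in each half | COC(=O)[C@]1(C)CC2=C3C=C(C(=O)[C@H](O)[C@@]3(C)[C@@H]3C[C@H]23)[C@](C)(C(=O)OC)CC2=C3C=C1C(=O)[C@H](O)[C@@]3(C)[C@@H]1C[C@H]21 | target

Total step count: 14. Longest linear sequence: 13 steps (steps 1–4 and 6–14; step 5 prepares the diene 9).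

The three steps most likely to fail are steps 12, 6 and 13, in that order; step 12 comes first because it bears the label "Proposed new method:".

First risk, step 12. What may go wrong: weak stereocontrol at C11 in the first, intermolecular bond formation; β-hydride loss from the tertiary alkylnickel species, which amounts to dehydrobromination to an unsaturated ester; hydrodehalogenation at C7 or C11; chain growth in place of ring closure. The fallback is stepwise, uses known two-electron chemistry, sets out from 16 and 17 and comes back to the route at 19. Zinc insertion into the C–Br bond of 16 (activated Zn dust, THF, rt) gives Reformatsky reagent F1. After removal of excess zinc it is coupled with the alkenyl iodide of 17 by palladium-catalysed α-alkenylation of a zinc ester enolate (Pd(dba)2, P(t-Bu)3, THF, rt), which gives the iodine-free open-chain dimer F2; its C11 epimers are separated at this stage. α-Iodination of the (11R) epimer (I2, pyridine, CH2Cl2) gives 18. Zinc insertion into the activated tertiary C–Br bond of 18, below the temperature at which the alkenyl iodide reacts, gives Reformatsky reagent F3, and the same palladium-catalysed α-alkenylation, now intramolecular and under high dilution, closes the 12-membered ring to 19.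

Second risk, step 6. What may go wrong: no cycloaddition at the fully substituted β-carbon, Lewis-acid opening of the cyclopropyl ketone, or desilylation and polymerisation of the diene. The fallback sets out from 7 and comes back to the route at 11. Bromination and dehydrobromination of 7 (Br2, CH2Cl2, −78 °C; then Et3N) give bromo enone F4, a more reactive dienophile. Its Diels–Alder reaction with 9 (toluene, 80 °C, or ZnBr2 in CH2Cl2) gives the 5-bromo adduct F5 with the same facial and regiochemical sense. Reduction of the α-bromo ketone of the adduct with Me2CuLi (THF, −78 °C) generates the C4 enolate regiospecifically, and trapping with PhNTf2 gives the enol triflate 11.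

Third risk, step 13. What may go wrong: oxidation at the vinylogous C15 position in place of C9, over-oxidation of the α-ketol, or incomplete double functionalisation. The fallback sets out from 19 and comes back to the route at 21. Kinetic α'-deprotonation and silylation (LiN(SiMe3)2, Me3SiCl, THF, −78 °C) give the bis(trimethylsilyl enol ether) F6. Rubottom oxidation (dimethyldioxirane, acetone, −40 °C; then dilute acid), with the oxidant entering anti to the axial CH3-14, should give the diol F7, 9,9'-di-epi-cycloshizukaol A. The K2CO3/MeOH equilibration used in step 14 then epimerises both C9 centres and gives 21.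

Further compounds

F1 | step 12 | Reformatsky reagent of 16, methyl 2-(bromozincio)-2-methyl-3-[(1R,3S,10S)-8-oxo-11,12,13,15-tetranorlindena-4,6-dien-4-yl]propanoate | COC(=O)C(C)([Zn]Br)CC1=C2C=CC(=O)C[C@@]2(C)[C@@H]3C[C@H]13
F2 | step 12 | iodine-free open-chain dimer (as 18 with H at C7 of the second unit) | COC(=O)C(C)(Br)CC1=C2C=C(C(=O)C[C@@]2(C)[C@@H]3C[C@H]13)[C@](C)(C(=O)OC)CC1=C2C=CC(=O)C[C@@]2(C)[C@@H]3C[C@H]13
F3 | step 12 | Reformatsky reagent of 18 | COC(=O)C(C)([Zn]Br)CC1=C2C=C(C(=O)C[C@@]2(C)[C@@H]3C[C@H]13)[C@](C)(C(=O)OC)CC1=C2C=C(I)C(=O)C[C@@]2(C)[C@@H]3C[C@H]13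
F4 | step 6 | bromo enone, (1S,5R)-3-bromo-4-methylbicyclo[3.1.0]hex-3-en-2-one | O=C1C(Br)=C(C)[C@@H]2C[C@H]12
F5 | step 6 | 5-bromo adduct, the 5-bromo analogue of 10 (bromine at C5 on the face of CH3-14) | O=C1[C@@]2(Br)CC=C(O[Si](C(C)C)(C(C)C)C(C)C)C[C@@]2(C)[C@@H]3C[C@H]13
F6 | step 13 | bis(trimethylsilyl enol ether) of 19 (C8–O–Si, C8=C9 in each half) | COC(=O)[C@]1(C)CC2=C3C=C(C(O[Si](C)(C)C)=C[C@@]3(C)[C@@H]3C[C@H]23)[C@](C)(C(=O)OC)CC2=C3C=C1C(O[Si](C)(C)C)=C[C@@]3(C)[C@@H]1C[C@H]21
F7 | step 13 | diol, 9,9'-di-epi-cycloshizukaol A (9S,9'S) | COC(=O)[C@]1(C)CC2=C3C=C(C(=O)[C@@H](O)[C@@]3(C)[C@@H]3C[C@H]23)[C@](C)(C(=O)OC)CC2=C3C=C1C(=O)[C@@H](O)[C@@]3(C)[C@@H]1C[C@H]21
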